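**Retrosynthetic overview**
- Target 9 comes from Pd(0) removal of a 4'-O-allyl group from 8; the allyl ether masks the B-ring phenol throughout.
- 8 comes from O-methylation of 7 at the 4-OH, the only OH para to the carbonyl and not hydrogen-bonded to it.
- 7 comes from double C-prenylation of acylphloroglucinol 4 at its two free ring carbons.
- 4 comes from Houben–Hoesch acylation of phloroglucinol with 4-(allyloxy)benzonitrile.
- No ring is formed: both benzene rings are bought, and the target has no stereocentre.

Assumption: the target is achiral, so there is no enantiomer to select, and 4-(allyloxy)benzonitrile is taken as a catalogue compound.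

**Route**

Step 1
Reactants: 1 phloroglucinol; 2 4-(allyloxy)benzonitrile
Product: 4 [4-(allyloxy)phenyl](2,4,6-trihydroxyphenyl)methanone, via ketiminium chloride 3 (not isolated)
Conditions: ZnCl2, HCl (g), Et2O, 0 °C to rt; then H2O, reflux
Reagents that add atoms: water, O
Why: Houben–Hoesch acylation, in which the HCl/ZnCl2-activated nitrile attacks the symmetric, very electron-rich triol (one possible regioisomer), the precipitating iminium salt stops the reaction at mono-acylation and water hydrolyses it to the ketone, with the allyl aryl ether expected to survive; no stereocentre is formed.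

Step 2
Reactants: 4 [4-(allyloxy)phenyl](2,4,6-trihydroxyphenyl)methanone; 5 prenyl bromide (2.2 equiv)
Product: 7 [4-(allyloxy)phenyl][2,4,6-trihydroxy-3,5-bis(3-methylbut-2-enyl)phenyl]methanone, via mono-C-prenyl ketone 6 (not isolated)
Conditions: 5% aq KOH, 0 °C
Reagents that add atoms: none
Why: Base-mediated C-alkylation (SN2) of the acylphloroglucinol polyanion, which in water reacts at the two free ring carbons C-3 and C-5 and rearomatises after each alkylation; the masked B-ring oxygen cannot be O-prenylated and no stereocentre is formed.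

Step 3
Reactants: 7 [4-(allyloxy)phenyl][2,4,6-trihydroxy-3,5-bis(3-methylbut-2-enyl)phenyl]methanone
Product: 8 [4-(allyloxy)phenyl][2,6-dihydroxy-4-methoxy-3,5-bis(3-methylbut-2-enyl)phenyl]methanone
Conditions: Me2SO4 (1.1 equiv), K2CO3 (1.1 equiv), acetone, rt
Reagents that add atoms: dimethyl sulfate, COS(=O)(=O)OC
Why: Regioselective Williamson O-methylation, in which one equivalent of weak base ionises only the most acidic OH (para to the carbonyl, not chelated) and the hard electrophile reacts at oxygen, leaving the two chelated ortho OH groups free.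

Step 4
Reactants: 8 [4-(allyloxy)phenyl][2,6-dihydroxy-4-methoxy-3,5-bis(3-methylbut-2-enyl)phenyl]methanone
Product: 9 vismiaphenone D
Conditions: Pd(PPh3)4 (5 mol%), morpholine (10 equiv), THF, rt
Reagents that add atoms: none
Why: Tsuji–Trost deallylation, in which Pd(0) ionises the aryl allyl ether to a π-allyl complex that excess morpholine traps irreversibly; the C-prenyl groups, the methyl ether and the ketone are not substrates.

**Compound list**

1 | phloroglucinol (benzene-1,3,5-triol) | Oc1cc(O)cc(O)c1 | starting material
2 | 4-(allyloxy)benzonitrile | C=CCOc1ccc(cc1)C#N | starting material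
3 | [4-(allyloxy)phenyl](2,4,6-trihydroxyphenyl)methaniminium chloride | C=CCOc1ccc(cc1)C(=[NH2+])c1c(O)cc(O)cc1O.[Cl-] | intermediate (not isolated)
4 | [4-(allyloxy)phenyl](2,4,6-trihydroxyphenyl)methanone | C=CCOc1ccc(cc1)C(=O)c1c(O)cc(O)cc1O | intermediate
5 | prenyl bromide (1-bromo-3-methylbut-2-ene) | CC(C)=CCBr | starting material
6 | [4-(allyloxy)phenyl][2,4,6-trihydroxy-3-(3-methylbut-2-enyl)phenyl]methanone | C=CCOc1ccc(cc1)C(=O)c1c(O)cc(O)c(CC=C(C)C)c1O | intermediate (not isolated)
7 | [4-(allyloxy)phenyl][2,4,6-trihydroxy-3,5-bis(3-methylbut-2-enyl)phenyl]methanone | C=CCOc1ccc(cc1)C(=O)c1c(O)c(CC=C(C)C)c(O)c(CC=C(C)C)c1O | intermediate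
8 | [4-(allyloxy)phenyl][2,6-dihydroxy-4-methoxy-3,5-bis(3-methylbut-2-enyl)phenyl]methanone | C=CCOc1ccc(cc1)C(=O)c1c(O)c(CC=C(C)C)c(OC)c(CC=C(C)C)c1O | intermediate
9 | vismiaphenone D, [2,6-dihydroxy-4-methoxy-3,5-bis(3-methylbut-2-enyl)phenyl](4-hydroxyphenyl)methanone (achiral) | COc1c(CC=C(C)C)c(O)c(C(=O)c2ccc(O)cc2)c(O)c1CC=C(C)C | target

**Totals**

Total step count: 4. Longest linear sequence: 4 steps.

**Three steps most likely to fail, with fallbacks**

Step 2 (double C-prenylation) is the weakest step: O-prenylation, mono-alkylation and geminal over-alkylation compete. The fallback sets out from 4 and comes back at 7. It replaces the anionic alkylation by an acid-mediated Friedel–Crafts prenylation with 2-methylbut-3-en-2-ol and BF3·OEt2 in dioxane at rt. The neutral phenol then reacts as an arene with a prenyl cation, which avoids the anionic over-alkylation pathways. Mono-prenyl ketone 6 is recovered and resubmitted. No new compound is made (entry F0 below).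

Step 3 (4-O-methylation) is next: the 4-OH of 7 sits between two prenyl groups, so over-methylation at an ortho OH or C-methylation may compete. The fallback sets out from 4 and comes back at 8 by reversing the order. Compound 4 is methylated first (Me2SO4, K2CO3, acetone), where the 4-OH is unhindered, to give [4-(allyloxy)phenyl](2,6-dihydroxy-4-methoxyphenyl)methanone F1. F1 is then C-prenylated twice with 5 in aqueous KOH at 0 °C, through [4-(allyloxy)phenyl][2,6-dihydroxy-4-methoxy-3-(3-methylbut-2-enyl)phenyl]methanone F2, to reach 8.

Step 1 (Hoesch acylation) is third: the electron-rich nitrile is a sluggish electrophile, and the allyl ether has to survive anhydrous HCl/ZnCl2. The fallback sets out from 1 and comes back at 4, using directed ortho-metalation instead of electrophilic substitution. Compound 1 is converted with NaH and MOMCl in DMF into 1,3,5-tris(methoxymethoxy)benzene F3. F3 is lithiated between two OMOM groups (n-BuLi, THF, 0 °C) to give 2,4,6-tris(methoxymethoxy)phenyllithium F4. F4 adds to nitrile 2 (−78 °C to rt) to give the N-lithio ketimine F5. HCl in aqueous MeOH at 60 °C then hydrolyses the imine and removes the three MOM groups in one operation to give 4.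

**Further compounds**

F0 | step 2 | none | none
F1 | step 3 | [4-(allyloxy)phenyl](2,6-dihydroxy-4-methoxyphenyl)methanone | C=CCOc1ccc(cc1)C(=O)c1c(O)cc(OC)cc1O
F2 | step 3 | [4-(allyloxy)phenyl][2,6-dihydroxy-4-methoxy-3-(3-methylbut-2-enyl)phenyl]methanone | C=CCOc1ccc(cc1)C(=O)c1c(O)cc(OC)c(CC=C(C)C)c1O
F3 | step 1 | 1,3,5-tris(methoxymethoxy)benzene | COCOc1cc(OCOC)cc(OCOC)c1
F4 | step 1 | 2,4,6-tris(methoxymethoxy)phenyllithium | [Li]c1c(OCOC)cc(OCOC)cc1OCOC
F5 | step 1 | N-lithio [4-(allyloxy)phenyl][2,4,6-tris(methoxymethoxy)phenyl]methanimine | C=CCOc1ccc(cc1)C(=N[Li])c1c(OCOC)cc(OCOC)cc1OCOC
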